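## Structural features

The target is an isoflavone: a 5,7-dihydroxychromen-4-one (rings A and C) that carries a tetrasubstituted benzene ring B at C3. Ring B is fused through C2' (oxygen) and C3' (carbon) to a 2H-pyran ring D, so rings B and D form a 5-hydroxy-2H-chromene joined to the chromone by the C3–C1' bond, ortho to the pyran oxygen. The only stereocentre is the quaternary C2'' of ring D, which bears the ring oxygen, a methyl group, a hydroxymethyl group and the C3''=C4'' alkene; it is S and has no stereogenic neighbour, so only absolute configuration has to be controlled. The fragile elements are the chromene (a tertiary allylic aryl ether beside an electron-rich styrene-type alkene, open to acid-induced ionisation and to thermal or photochemical electrocyclic ring opening, either of which would racemise C2''), the chromone C2 position (attacked by strong base) and the three free phenols. The real difficulty is to place the oxygen-bearing quaternary stereocentre as one enantiomer on the contiguously 1',2',3',4'-substituted ring B and then to build the pyranone next to it without ever breaking the C2''–O bond. The key step exploits ring A: C4a lies between the O1-bearing C8a and the oxygenated C5 and para to the oxygenated C7, and in the open precursor the two carbons ortho to the aryl ether oxygen are equivalent by symmetry, so an acyl carbon (the future C4) tethered through O1, C2 and C3 can only form the C4–C4a bond.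

## Logic of the disconnections

**21 ⇒ 20.** The four O–Si bonds (O5, O7, O4' and the primary oxygen on C2'') are cut. One kind of silyl ether on every hydroxyl allows an acyl chloride and a Lewis acid earlier and lets a single fluoride treatment end the route. The last step then creates no skeletal bond. It demands a buffered fluoride source, because the chromone C2 is base-sensitive.

**20 ⇒ 18 (through 19).** The C4–C4a bond of ring C is cut. C4a is the most nucleophilic carbon of ring A, and once the bond is cut ring A is a symmetric 3,5-dioxygenated aryl ether, so the forward acylation has no regiochemical choice. Ring C disappears and the chromone becomes an acrylic acid with ring B on Cα and an aryl vinyl ether on Cβ. The forward step must generate the acyl electrophile without protic acid, needs carboxyl and aryloxy cis (or able to become cis), and must be faster at ring A than at ring B, its ortho oxygen or the chromene alkene.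

**18 ⇒ 17.** The O–allyl bond of an ester is cut (functional-group change only). Hydroxide cannot free the acid, since it would add to the β-aryloxy acrylate and strip aryl silyl ethers. An allyl ester is removed by zerovalent palladium under neutral conditions; the catalyst must ionise only that ester.

**17 ⇒ 14 + 16.** The O1–C2 bond of the vinyl ether is cut. Ring A becomes a symmetric phenol, and C2 becomes the β-carbon of an acrylate bearing a sulfonate, an electrophile for addition–elimination. The forward step must occur at carbon rather than sulfur and through the phenoxide oxygen rather than a ring carbon; Z geometry is desirable but not critical.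

**16 ⇒ 15.** Two O–Si bonds are cut. The demand is a statistical bis-silylation with chromatographic separation, acceptable because 15 is a bulk chemical.

**14 ⇒ 13 ⇒ 10 + 12.** First the O–S bond of the enol tosylate is cut. Then the C2–C3 and C3–C1' bonds are cut and C1' is reconnected to C2: C2 is the formyl carbon of 10, C3 is the diazo carbon of 12, and ring B migrates from one to the other in the forward reaction. Both missing carbons of ring C and the ester arrive in one step, in place of a one-carbon homologation followed by formylation. Aryl migration must outrun hydride migration (favoured by an electron-rich ring), and the acid catalyst must spare silyl ethers and chromene. 12 ⇒ 11 cuts the C=N2 unit back to a C–Br bond.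

**10 ⇒ 9.** The C4''–C3' bond of ring D is cut, leaving an aryl propargyl ether whose alkyne terminus faces the only free ortho carbon of ring B. Ring D is removed without touching the C2''–O bond. The forward step must be a direct hydroarylation; a thermal sigmatropic route would break and remake that bond and lose the configuration.

**9 ⇒ 5 + 7 (through 8).** The aryl C2'–O bond is cut. The formyl group that later becomes C2 is ortho to this bond and activates a fluoride for substitution, and the oxygen comes from the alkoxide, so the bond between oxygen and the stereocentre stays intact. The molecule falls into a small chiral alcohol and a simple arene. A hindered tertiary alkoxide must attack the ring carbon faster than silicon or the aldehyde. 7 ⇒ 6 cuts one O–Si bond.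

**5 ⇒ 4 ⇒ 3 ⇒ 1 (through 2).** The O–Si bond is cut, then the bond between the primary oxygen and its CH2 (oxirane opening), then the C≡C bond, whose terminal carbon is added to the formyl carbon of 2 (the hydroxymethyl carbon of 1). This maps the hydroxymethyl carbon of 1 onto C3'' and the oxirane CH2 onto the hydroxymethyl group of 21, the only mapping that turns the configuration of 1 into that of 21. The oxirane must be opened at its CH2 under basic conditions so the quaternary C–O bond is never broken, and the volatile 2 and 3 must be handled in solution.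

## Other disconnections considered

Alternative 1: The cut is the aryl C2'–O bond of ring D, closed last on a ring-B fragment not yet attached to the chromone. The bromo alcohol A2 would be treated with Pd(OAc)2, a bulky di-tert-butyl(biaryl)phosphine and Cs2CO3; oxidative addition into C–Br (preferred over C–Cl), alkoxide binding and C–O reductive elimination would give the chromene A1, whose chloride is kept for the later union at C1'.
- In favour: the O–C2'' bond of the carbinol is never broken, so the stereocentre is carried through exactly as in the chosen plan (equal on this point). A tertiary alkoxide has no hydrogen on the carbinol carbon, so β-hydride elimination from the palladium alkoxide is closed. The Z alkene holds the hydroxyl next to the halide. No Lewis acid or acyl cation meets the chromene and the isoflavone bond would come from a convergent cross-coupling; on convergence and mildness toward the chromene this plan is the better one.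
- Against: reductive elimination of a hindered tertiary alkoxide is slow and the bromide is flanked on both sides. A2 is a Z-styrenyl tertiary allylic alcohol, prone to ionisation and Z/E isomerisation. A ring with four contiguous, differentiated substituents and a Z alkene must first be assembled. The chloride left in A1 is hindered and electron-rich. Two protecting-group families mean an acidic deprotection on the finished chromene.
- Comparison: structurally both rely on a preformed enantiopure tertiary alcohol. Mechanistically the chosen plan replaces two palladium couplings by an SNAr and a hydroarylation and uses the formyl group twice (activator, then source of C2), so no halogen differentiation is needed. Step counts are probably close up to the chromene, after which this alternative still needs two palladium steps.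

Alternative 2: The cut is the O–C2'' bond at the stereocentre itself. The epoxy alcohol A4 (its oxirane from a Sharpless asymmetric epoxidation of an E-configured allylic alcohol side chain) would be opened by the C2' phenol under catalytic camphorsulfonic acid at the tertiary carbon (6-endo, inversion) to give the chroman-3-ol A3.
- In favour: configuration comes from a catalytic, reagent-controlled reaction, so either enantiomer is available and no chiral-pool fragment is carried; on this point it is better than the chosen plan. The isoflavone core is complete before the sensitive chromene exists. Under acid the tertiary carbon carries more positive charge, which favours the endo opening.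
- Against: the C–O bond at C2'' is formed in the key step, so enantiomeric purity depends on clean inversion at a tertiary carbon under acid, where a loose, cation-like transition state can leak to retention. 5-exo attack at the secondary carbon competes. A3 still lacks the C3''–C4'' alkene, which requires selective dehydration of the secondary alcohol beside the primary one, and three MOM groups must be removed with acid from an acid-sensitive chromene.
- Comparison: structurally this is more direct up to A3. Mechanistically it stakes the stereocentre on a borderline SN1/SN2 event, whereas the chosen plan never breaks the C2''–O bond. It needs at least three operations after A3. The two are equal in having no regiochemical problem on ring A.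

Alternative 3: The cut removes ring B: C5'–C6', C2'–C3', C4'–C5' and C1'–C2' are traced back to the chromon-3-yl diazo enone A6 and the siloxyalkyne A7. On irradiation A6 would undergo Wolff rearrangement to a vinylketene, which adds to A7 in a [2+2] sense; four-electron opening of the cyclobutenone and six-electron closure of the dienylketene would give the phenol A5.
- In favour: all four substituents of ring B are placed by the polarity of the ketene–ynol ether cycloaddition, four C–C bonds form in one operation, and rings A and C are present from the start. In convergence and regiochemical certainty of ring B this plan is better than the chosen one.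
- Against: A5 has neither ring D nor the stereocentre, so the hardest problem (enantioselective closure of the 2'-hydroxyl onto the trisubstituted alkene with creation of the quaternary centre and the C3''–C4'' alkene) is only postponed. The chromone enone is a chromophore and Michael acceptor, so competing photochemistry of A6 is a concern. A6 and A7 are sensitive and each takes several steps. Three protecting-group types need acidic and oxidative removals.
- Comparison: the chosen plan forms one bond in its key step and relies on symmetry rather than a cascade, has the stereocentre from the first step and ends with one deprotection. The alternative is expected to be longer once the conversion of A5 into 21 is counted.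

Key step: step 13

Remarks on the chemistry:
- Ring closure needs carboxyl and aryloxy cis (Z) in 18. Compounds 13, 14 and 17–19 are written as Z isomers; any E material is expected to converge in step 13.
- Allyl diazoacetate 12 is prepared (step 7) and used as a solution; it is not assumed to be purchasable.
- All four silyl groups of 18 are identical (triisopropylsilyl); the ring closure is run with a hindered pyridine as proton trap and at high dilution.

## Route

Step 1
Reactants: 1 (S)-2-methylglycidol
Product: 3 (S)-2-ethynyl-2-methyloxirane, via (R)-2-methyloxirane-2-carbaldehyde 2 (not isolated)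
Conditions: (COCl)2, DMSO, CH2Cl2, −78 °C; Et3N, −78 → 0 °C; then MeOH, K2CO3, dimethyl (1-diazo-2-oxopropyl)phosphonate, 0 °C → rt; product kept as a concentrated pentane solution
Reagents that add atoms: dimethyl (1-diazo-2-oxopropyl)phosphonate, CC(=O)C(=[N+]=[N-])P(=O)(OC)OC
Why: Swern oxidation followed without isolation by Seyferth–Gilbert homologation with the Ohira–Bestmann reagent; the α-carbon is quaternary and cannot epimerise, and telescoping avoids isolating the volatile aldehyde. The hydroxymethyl carbon of 1 becomes the alkyne carbon, which fixes the mapping of the stereocentre onto 21.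

Step 2
Reactants: 3 (S)-2-ethynyl-2-methyloxirane
Product: 4 (S)-2-methylbut-3-yne-1,2-diol
Conditions: KOH (2 M aq), DMSO, 60 °C, sealed vessel; neutralise, continuous extraction with EtOAc
Reagents that add atoms: water, O
Why: SN2 opening of the oxirane by hydroxide at the unsubstituted CH2; the quaternary C–O bond is untouched, so configuration is retained. Base is used because acid would open at the tertiary propargylic carbon with loss of configuration.

Step 3
Reactants: 4 (S)-2-methylbut-3-yne-1,2-diol
Product: 5 (S)-2-methyl-1-(triisopropylsilyloxy)but-3-yn-2-ol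
Conditions: TIPSCl (1.05 equiv), imidazole, CH2Cl2, 0 °C → rt
Reagents that add atoms: chlorotriisopropylsilane (TIPSCl), CC(C)[Si](Cl)(C(C)C)C(C)C
Why: Silylation of the primary hydroxyl; the bulky chlorosilane does not react with the tertiary propargylic alcohol, which stays free for step 5.

Step 4
Reactants: 6 2-fluoro-4-hydroxybenzaldehyde
Product: 7 2-fluoro-4-(triisopropylsilyloxy)benzaldehyde
Conditions: TIPSCl, imidazole, DMF, rt
Reagents that add atoms: chlorotriisopropylsilane (TIPSCl), CC(C)[Si](Cl)(C(C)C)C(C)C
Why: Standard phenol silylation; the triisopropylsilyl ether is the aryl silyl ether most resistant to base, and a free phenoxide para to the formyl group would switch off the SNAr of step 5.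

Step 5
Reactants: 5 (S)-2-methyl-1-(triisopropylsilyloxy)but-3-yn-2-ol; 7 2-fluoro-4-(triisopropylsilyloxy)benzaldehyde
Product: 9 (S)-2-{[2-methyl-1-(triisopropylsilyloxy)but-3-yn-2-yl]oxy}-4-(triisopropylsilyloxy)benzaldehyde, via potassium tert-alkoxide 8 (not isolated)
Conditions: KN(SiMe3)2 (1.0 equiv), THF, −40 °C; then 7, toluene–THF, −40 → 0 °C
Reagents that add atoms: none
Why: Nucleophilic aromatic substitution (addition–elimination) of fluoride ortho to the formyl group by the potassium alkoxide, helped by potassium bridging the carbonyl oxygen and the incoming alkoxide. The oxygen comes from the alcohol, so the O–C bond at the stereocentre is not broken and the S configuration is retained.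

Step 6
Reactants: 9 (S)-2-{[2-methyl-1-(triisopropylsilyloxy)but-3-yn-2-yl]oxy}-4-(triisopropylsilyloxy)benzaldehyde
Product: 10 (S)-2-methyl-5-(triisopropylsilyloxy)-2-[(triisopropylsilyloxy)methyl]-2H-chromene-8-carbaldehyde
Conditions: Ph3PAuNTf2 (3 mol %), CH2Cl2, rt
Reagents that add atoms: none
Why: Gold-catalysed 6-endo-dig hydroarylation of an aryl propargyl ether; the only free ortho carbon (between the two oxygens) attacks the activated terminal alkyne carbon and protodeauration gives the 2H-chromene. The C2''–O bond is not broken, so configuration is retained, unlike a thermal propargyl Claisen cascade, which would pass through an achiral o-quinone methide.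

Step 7
Reactants: 11 allyl bromoacetate
Product: 12 allyl diazoacetate
Conditions: N,N'-ditosylhydrazine, DBU, THF, 0 °C; used as a dried CH2Cl2 solution, not concentrated
Reagents that add atoms: N,N'-ditosylhydrazine, Cc1ccc(cc1)S(=O)(=O)NNS(=O)(=O)c1ccc(C)cc1
Why: N-alkylation of the bis-sulfonyl hydrazine by the bromoacetate and two base-induced losses of sulfinate give the diazo ester, an established preparation of diazoacetates from bromoacetates. The allyl ester is chosen so the acid can later be freed without hydroxide.

Step 8
Reactants: 10 (S)-2-methyl-5-(triisopropylsilyloxy)-2-[(triisopropylsilyloxy)methyl]-2H-chromene-8-carbaldehyde; 12 allyl diazoacetate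
Product: 13 allyl (Z)-3-hydroxy-2-{(S)-2-methyl-5-(triisopropylsilyloxy)-2-[(triisopropylsilyloxy)methyl]-2H-chromen-8-yl}acrylate
Conditions: HBF4·OEt2 (10 mol %), CH2Cl2, −78 °C, slow addition of 12
Reagents that add atoms: none
Why: Acid-catalysed addition of the diazo ester to the aldehyde gives a β-hydroxy diazonium ion that loses N2 with 1,2-aryl shift, the aryl-migration counterpart of the Roskamp reaction and known for electron-rich benzaldehydes. The ortho-alkoxy, para-silyloxy ring migrates in preference to hydride, and the α-formyl ester rests as the hydrogen-bonded Z enol.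

Step 9
Reactants: 13 allyl (Z)-3-hydroxy-2-{(S)-2-methyl-5-(triisopropylsilyloxy)-2-[(triisopropylsilyloxy)methyl]-2H-chromen-8-yl}acrylate
Product: 14 allyl (Z)-2-{(S)-2-methyl-5-(triisopropylsilyloxy)-2-[(triisopropylsilyloxy)methyl]-2H-chromen-8-yl}-3-(tosyloxy)acrylate
Conditions: TsCl, Me2NCH2CH2NMe2 (TMEDA), LiCl, MeCN, 0 °C
Reagents that add atoms: p-toluenesulfonyl chloride (TsCl), Cc1ccc(cc1)S(Cl)(=O)=O
Why: O-sulfonylation of the enolate of an α-formyl ester; lithium chelated between the enolate and ester oxygens keeps them cis, so the tosyloxy group is placed cis to the ester (Z). The conditions are non-nucleophilic and spare the aryl silyl ethers and the allyl ester.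

Step 10
Reactants: 15 phloroglucinol
Product: 16 3,5-bis(triisopropylsilyloxy)phenol
Conditions: TIPSCl (2.0 equiv), imidazole, DMF, 0 °C → rt; chromatographic separation from mono- and tris-silyl ethers
Reagents that add atoms: chlorotriisopropylsilane (TIPSCl), CC(C)[Si](Cl)(C(C)C)C(C)C
Why: Statistical silylation of a C3-symmetric triol; the bis-ether is the only product with one free hydroxyl flanked by two equivalent ortho carbons, and the other fractions can be recycled by desilylation.

Step 11
Reactants: 14 allyl (Z)-2-{(S)-2-methyl-5-(triisopropylsilyloxy)-2-[(triisopropylsilyloxy)methyl]-2H-chromen-8-yl}-3-(tosyloxy)acrylate; 16 3,5-bis(triisopropylsilyloxy)phenol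
Product: 17 allyl (Z)-3-[3,5-bis(triisopropylsilyloxy)phenoxy]-2-{(S)-2-methyl-5-(triisopropylsilyloxy)-2-[(triisopropylsilyloxy)methyl]-2H-chromen-8-yl}acrylate
Conditions: Cs2CO3, MeCN, 0 °C → rt
Reagents that add atoms: none
Why: Nucleophilic vinylic substitution (addition–elimination) at the β-carbon of the acrylate by the caesium phenoxide; the ester-stabilised carbanion should expel tosylate mainly with retention, and any E isomer is harmless because both geometries converge in step 13. Attack through oxygen at the activated sp2 carbon is expected to beat attack at sulfur of the tosylate or through a ring carbon in a polar aprotic medium.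

Step 12
Reactants: 17 allyl (Z)-3-[3,5-bis(triisopropylsilyloxy)phenoxy]-2-{(S)-2-methyl-5-(triisopropylsilyloxy)-2-[(triisopropylsilyloxy)methyl]-2H-chromen-8-yl}acrylate
Product: 18 (Z)-3-[3,5-bis(triisopropylsilyloxy)phenoxy]-2-{(S)-2-methyl-5-(triisopropylsilyloxy)-2-[(triisopropylsilyloxy)methyl]-2H-chromen-8-yl}acrylic acid
Conditions: Pd(PPh3)4 (5 mol %), morpholine, THF, rt; pH 5 phosphate buffer wash
Reagents that add atoms: none
Why: Tsuji–Trost deallylation: zerovalent palladium ionises the allyl ester and morpholine traps the π-allyl fragment, freeing the acid under neutral conditions that leave the silyl ethers, the enol ether and the chromene alone.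

Step 13
Reactants: 18 (Z)-3-[3,5-bis(triisopropylsilyloxy)phenoxy]-2-{(S)-2-methyl-5-(triisopropylsilyloxy)-2-[(triisopropylsilyloxy)methyl]-2H-chromen-8-yl}acrylic acid
Product: 20 5,7-bis(triisopropylsilyloxy)-3-{(S)-2-methyl-5-(triisopropylsilyloxy)-2-[(triisopropylsilyloxy)methyl]-2H-chromen-8-yl}-4H-chromen-4-one, via acryloyl chloride 19 (not isolated)
Conditions: 1-chloro-N,N,2-trimethylprop-1-en-1-amine (1.2 equiv), CH2Cl2, 0 °C → rt; dilute to 0.005 M, 2,6-di-tert-butyl-4-methylpyridine (1.5 equiv), SnCl4 (1.2 equiv), −78 → −40 °C
Reagents that add atoms: none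
Why: The chloroenamine converts the acid into acyl chloride 19 without releasing HCl, so the silyl ethers and chromene are untouched. SnCl4 then ionises 19 to an acylium ion (or its chloride complex) whose charge is shared with the vinyl ether oxygen; this lowers the barrier to rotation about C2=C3, so E material feeds the reactive Z form. Ring A attacks through the carbon ortho to the ether oxygen (also ortho to one silyloxy group and para to the other) and the arenium ion loses a proton to the hindered pyridine: an intramolecular Friedel–Crafts acylation whose closest known type is the acid-mediated cyclisation of 3-aryloxyacrylic acids to chromones. Ring C closes in a 6-exo-trig mode at the acyl carbon (6-exo-dig for the free acylium), with the C4a–C8a bond inside the new ring. No stereocentre is created, and C2'' is remote with its C–O bond not involved. Regioselectivity is not an issue because the two ortho carbons of the 3,5-disilyloxyphenoxy group are symmetry-equivalent. The chemoselectivity needed is for ring A over ring B, its ortho oxygen and the chromene alkene; it is secured by the three-atom tether, high dilution, low temperature and the proton trap.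

Step 14
Reactants: 20 5,7-bis(triisopropylsilyloxy)-3-{(S)-2-methyl-5-(triisopropylsilyloxy)-2-[(triisopropylsilyloxy)methyl]-2H-chromen-8-yl}-4H-chromen-4-one
Product: 21 5,7-dihydroxy-3-[(S)-5-hydroxy-2-(hydroxymethyl)-2-methyl-2H-chromen-8-yl]-4H-chromen-4-one
Conditions: Bu4NF (TBAF, 6 equiv), AcOH (6 equiv), THF, 0 °C → rt
Reagents that add atoms: none
Why: Fluoride-induced cleavage of three aryl and one primary alkyl silyl ether; acetic acid buffers the phenoxides so the chromone C2 and the chromene are not exposed to strong base, and no step after ring closure touches C2''.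

## Compound list

1 | (S)-2-methylglycidol [(S)-(2-methyloxiran-2-yl)methanol] | OC[C@@]1(C)CO1 | starting material
2 | (R)-2-methyloxirane-2-carbaldehyde | O=C[C@@]1(C)CO1 | intermediate (not isolated)
3 | (S)-2-ethynyl-2-methyloxirane | C#C[C@@]1(C)CO1 | intermediate
4 | (S)-2-methylbut-3-yne-1,2-diol | C#C[C@@](O)(C)CO | intermediate
5 | (S)-2-methyl-1-(triisopropylsilyloxy)but-3-yn-2-ol | C#C[C@@](O)(C)CO[Si](C(C)C)(C(C)C)C(C)C | intermediate
6 | 2-fluoro-4-hydroxybenzaldehyde | O=Cc1ccc(O)cc1F | starting material
7 | 2-fluoro-4-(triisopropylsilyloxy)benzaldehyde | O=Cc1ccc(O[Si](C(C)C)(C(C)C)C(C)C)cc1F | intermediate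
8 | potassium (S)-2-methyl-1-(triisopropylsilyloxy)but-3-yn-2-olate | C#C[C@@]([O-])(C)CO[Si](C(C)C)(C(C)C)C(C)C.[K+] | intermediate (not isolated)
9 | (S)-2-{[2-methyl-1-(triisopropylsilyloxy)but-3-yn-2-yl]oxy}-4-(triisopropylsilyloxy)benzaldehyde | O=Cc1ccc(O[Si](C(C)C)(C(C)C)C(C)C)cc1O[C@@](C)(C#C)CO[Si](C(C)C)(C(C)C)C(C)C | intermediate
10 | (S)-2-methyl-5-(triisopropylsilyloxy)-2-[(triisopropylsilyloxy)methyl]-2H-chromene-8-carbaldehyde | O=Cc1ccc(O[Si](C(C)C)(C(C)C)C(C)C)c2C=C[C@@](C)(CO[Si](C(C)C)(C(C)C)C(C)C)Oc12 | intermediate
11 | allyl bromoacetate | C=CCOC(=O)CBr | starting material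
12 | allyl diazoacetate | C=CCOC(=O)C=[N+]=[N-] | intermediate
13 | allyl (Z)-3-hydroxy-2-{(S)-2-methyl-5-(triisopropylsilyloxy)-2-[(triisopropylsilyloxy)methyl]-2H-chromen-8-yl}acrylate | O/C=C(\C(=O)OCC=C)c1ccc(O[Si](C(C)C)(C(C)C)C(C)C)c2C=C[C@@](C)(CO[Si](C(C)C)(C(C)C)C(C)C)Oc12 | intermediate
14 | allyl (Z)-2-{(S)-2-methyl-5-(triisopropylsilyloxy)-2-[(triisopropylsilyloxy)methyl]-2H-chromen-8-yl}-3-(tosyloxy)acrylate | Cc1ccc(cc1)S(=O)(=O)O/C=C(\C(=O)OCC=C)c1ccc(O[Si](C(C)C)(C(C)C)C(C)C)c2C=C[C@@](C)(CO[Si](C(C)C)(C(C)C)C(C)C)Oc12 | intermediate
15 | phloroglucinol (benzene-1,3,5-triol) | Oc1cc(O)cc(O)c1 | starting material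
16 | 3,5-bis(triisopropylsilyloxy)phenol | Oc1cc(O[Si](C(C)C)(C(C)C)C(C)C)cc(O[Si](C(C)C)(C(C)C)C(C)C)c1 | intermediate
17 | allyl (Z)-3-[3,5-bis(triisopropylsilyloxy)phenoxy]-2-{(S)-2-methyl-5-(triisopropylsilyloxy)-2-[(triisopropylsilyloxy)methyl]-2H-chromen-8-yl}acrylate | C=CCOC(=O)/C(=C\Oc1cc(O[Si](C(C)C)(C(C)C)C(C)C)cc(O[Si](C(C)C)(C(C)C)C(C)C)c1)c1ccc(O[Si](C(C)C)(C(C)C)C(C)C)c2C=C[C@@](C)(CO[Si](C(C)C)(C(C)C)C(C)C)Oc12 | intermediate
18 | (Z)-3-[3,5-bis(triisopropylsilyloxy)phenoxy]-2-{(S)-2-methyl-5-(triisopropylsilyloxy)-2-[(triisopropylsilyloxy)methyl]-2H-chromen-8-yl}acrylic acid | OC(=O)/C(=C\Oc1cc(O[Si](C(C)C)(C(C)C)C(C)C)cc(O[Si](C(C)C)(C(C)C)C(C)C)c1)c1ccc(O[Si](C(C)C)(C(C)C)C(C)C)c2C=C[C@@](C)(CO[Si](C(C)C)(C(C)C)C(C)C)Oc12 | intermediate (precursor of the key step)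
19 | (Z)-3-[3,5-bis(triisopropylsilyloxy)phenoxy]-2-{(S)-2-methyl-5-(triisopropylsilyloxy)-2-[(triisopropylsilyloxy)methyl]-2H-chromen-8-yl}acryloyl chloride | ClC(=O)/C(=C\Oc1cc(O[Si](C(C)C)(C(C)C)C(C)C)cc(O[Si](C(C)C)(C(C)C)C(C)C)c1)c1ccc(O[Si](C(C)C)(C(C)C)C(C)C)c2C=C[C@@](C)(CO[Si](C(C)C)(C(C)C)C(C)C)Oc12 | intermediate (not isolated)
20 | 5,7-bis(triisopropylsilyloxy)-3-{(S)-2-methyl-5-(triisopropylsilyloxy)-2-[(triisopropylsilyloxy)methyl]-2H-chromen-8-yl}-4H-chromen-4-one | C[C@@]1(CO[Si](C(C)C)(C(C)C)C(C)C)C=Cc2c(O[Si](C(C)C)(C(C)C)C(C)C)ccc(-c3coc4cc(O[Si](C(C)C)(C(C)C)C(C)C)cc(O[Si](C(C)C)(C(C)C)C(C)C)c4c3=O)c2O1 | intermediate (product of the key step)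
21 | 5,7-dihydroxy-3-[(S)-5-hydroxy-2-(hydroxymethyl)-2-methyl-2H-chromen-8-yl]-4H-chromen-4-one (CNP0141863.1) | C[C@@]1(CO)C=Cc2c(O)ccc(-c3coc4cc(O)cc(O)c4c3=O)c2O1 | target

## Step count and least certain steps

Total: 14 steps. Longest linear sequence: 11 steps (steps 1, 2, 3, 5, 6, 8, 9, 11, 12, 13, 14, from 1 to 21).

**Step 13 (key step).**
- What may go wrong: capture of the acylium by the ortho ether oxygen of ring B followed by heterolysis of the tertiary allylic C2''–O bond (dealkylative lactonisation); Lewis-acid opening or oligomerisation of the chromene; slow attack at a ring carbon shielded by the neighbouring triisopropylsilyloxy group, giving time for intermolecular acylation of ring B.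
- Why: the electrophile is generated beside an electron-rich, acid-labile chromene.
- Fallback (polarity reversed, no Lewis acid): it sets out from 16 and 14 and returns at 20. 16 would be iodinated ortho to the free hydroxyl (N-iodosuccinimide, CH2Cl2, 0 °C; the position between the two silyloxy groups is shielded) to give 2-iodo-3,5-bis(triisopropylsilyloxy)phenol F1. F1 would displace the tosylate of 14 under the conditions of step 11 to give allyl (Z)-3-[2-iodo-3,5-bis(triisopropylsilyloxy)phenoxy]-2-{(S)-2-methyl-5-(triisopropylsilyloxy)-2-[(triisopropylsilyloxy)methyl]-2H-chromen-8-yl}acrylate F2. Iodine–lithium exchange (t-BuLi, 2 equiv, THF–Et2O, −100 °C) would make the same ring carbon a nucleophile that attacks the allyl ester in a Parham-type cyclisation, closing ring C and giving 20; step 14 then follows.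

**Step 8.**
- What may go wrong: competing 1,2-hydride shift in the diazonium adduct (leading to the β-keto ester), and acid-induced loss of a silyl group or hydration and oligomerisation of the chromene.
- Fallback (stepwise homologation, then formylation): it sets out from 10 and returns at 13. Wittig methoxymethylenation of 10 ((methoxymethyl)triphenylphosphonium chloride, KN(SiMe3)2, THF, 0 °C) would give (S)-8-(2-methoxyvinyl)-2-methyl-5-(triisopropylsilyloxy)-2-[(triisopropylsilyloxy)methyl]-2H-chromene F3. Brief hydrolysis (aq. HCl, THF, 0 °C) would give 2-{(S)-2-methyl-5-(triisopropylsilyloxy)-2-[(triisopropylsilyloxy)methyl]-2H-chromen-8-yl}acetaldehyde F4. Pinnick oxidation (NaClO2, NaH2PO4, 2-methylbut-2-ene, t-BuOH–H2O) would give 2-{(S)-2-methyl-5-(triisopropylsilyloxy)-2-[(triisopropylsilyloxy)methyl]-2H-chromen-8-yl}acetic acid F5. Alkylation (allyl bromide, K2CO3, DMF) would give allyl 2-{(S)-2-methyl-5-(triisopropylsilyloxy)-2-[(triisopropylsilyloxy)methyl]-2H-chromen-8-yl}acetate F6. Claisen formylation (LiN(i-Pr)2, THF, −78 °C, then allyl formate) would give 13.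

**Step 5.**
- What may go wrong: transfer of the aryl silyl group to the alkoxide (attack at silicon, releasing a phenoxide that no longer undergoes substitution), and reversible capture of the alkoxide by the formyl group, both slowing a substitution already retarded by the tertiary nucleophile.
- Fallback (base-inert phenol protection): it sets out from 6, uses alkoxide 8 made from 5 as in the main route, and returns at 10. 6 would be converted (MOMCl, i-Pr2NEt, CH2Cl2) into 2-fluoro-4-(methoxymethoxy)benzaldehyde F7. Substitution with 8 would give (S)-4-(methoxymethoxy)-2-{[2-methyl-1-(triisopropylsilyloxy)but-3-yn-2-yl]oxy}benzaldehyde F8. Hydroarylation with Ph3PAuNTf2 as in step 6 would give (S)-5-(methoxymethoxy)-2-methyl-2-[(triisopropylsilyloxy)methyl]-2H-chromene-8-carbaldehyde F9. Acetal cleavage (ZnBr2, n-PrSH, CH2Cl2, 0 °C) would give (S)-5-hydroxy-2-methyl-2-[(triisopropylsilyloxy)methyl]-2H-chromene-8-carbaldehyde F10, and silylation (TIPSCl, imidazole, DMF) would give 10.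

**Step 1.**
- What may go wrong: evaporative loss of the low-boiling epoxy aldehyde and ethynyloxirane during handling, and methanolysis of the oxirane under the homologation conditions.
- Fallback (oxirane opened first, no volatile intermediates): it sets out from 1 and returns at 4. 1 would be opened at its oxirane CH2 by 4-methoxybenzyl alkoxide (NaH, 4-methoxybenzyl alcohol, DMF, 60 °C; a Payne rearrangement of 1 is degenerate and leads to the same enantiomer) to give (S)-3-(4-methoxybenzyloxy)-2-methylpropane-1,2-diol F11. Oxidation of the primary hydroxyl (TEMPO, PhI(OAc)2, CH2Cl2) would give (R)-2-hydroxy-3-(4-methoxybenzyloxy)-2-methylpropanal F12. Homologation with the Ohira–Bestmann reagent (K2CO3, MeOH) would give (S)-1-(4-methoxybenzyloxy)-2-methylbut-3-yn-2-ol F13, and oxidative debenzylation (DDQ, CH2Cl2–H2O) would give 4.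

## Further compounds

F1 | step 13 | 2-iodo-3,5-bis(triisopropylsilyloxy)phenol | Oc1cc(O[Si](C(C)C)(C(C)C)C(C)C)cc(O[Si](C(C)C)(C(C)C)C(C)C)c1I
F2 | step 13 | allyl (Z)-3-[2-iodo-3,5-bis(triisopropylsilyloxy)phenoxy]-2-{(S)-2-methyl-5-(triisopropylsilyloxy)-2-[(triisopropylsilyloxy)methyl]-2H-chromen-8-yl}acrylate | C=CCOC(=O)/C(=C\Oc1cc(O[Si](C(C)C)(C(C)C)C(C)C)cc(O[Si](C(C)C)(C(C)C)C(C)C)c1I)c1ccc(O[Si](C(C)C)(C(C)C)C(C)C)c2C=C[C@@](C)(CO[Si](C(C)C)(C(C)C)C(C)C)Oc12
F3 | step 8 | (S)-8-(2-methoxyvinyl)-2-methyl-5-(triisopropylsilyloxy)-2-[(triisopropylsilyloxy)methyl]-2H-chromene (mixture of enol ether isomers) | COC=Cc1ccc(O[Si](C(C)C)(C(C)C)C(C)C)c2C=C[C@@](C)(CO[Si](C(C)C)(C(C)C)C(C)C)Oc12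
F4 | step 8 | 2-{(S)-2-methyl-5-(triisopropylsilyloxy)-2-[(triisopropylsilyloxy)methyl]-2H-chromen-8-yl}acetaldehyde | O=CCc1ccc(O[Si](C(C)C)(C(C)C)C(C)C)c2C=C[C@@](C)(CO[Si](C(C)C)(C(C)C)C(C)C)Oc12
F5 | step 8 | 2-{(S)-2-methyl-5-(triisopropylsilyloxy)-2-[(triisopropylsilyloxy)methyl]-2H-chromen-8-yl}acetic acid | OC(=O)Cc1ccc(O[Si](C(C)C)(C(C)C)C(C)C)c2C=C[C@@](C)(CO[Si](C(C)C)(C(C)C)C(C)C)Oc12
F6 | step 8 | allyl 2-{(S)-2-methyl-5-(triisopropylsilyloxy)-2-[(triisopropylsilyloxy)methyl]-2H-chromen-8-yl}acetate | C=CCOC(=O)Cc1ccc(O[Si](C(C)C)(C(C)C)C(C)C)c2C=C[C@@](C)(CO[Si](C(C)C)(C(C)C)C(C)C)Oc12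
F7 | step 5 | 2-fluoro-4-(methoxymethoxy)benzaldehyde | O=Cc1ccc(OCOC)cc1F
F8 | step 5 | (S)-4-(methoxymethoxy)-2-{[2-methyl-1-(triisopropylsilyloxy)but-3-yn-2-yl]oxy}benzaldehyde | O=Cc1ccc(OCOC)cc1O[C@@](C)(C#C)CO[Si](C(C)C)(C(C)C)C(C)C
F9 | step 5 | (S)-5-(methoxymethoxy)-2-methyl-2-[(triisopropylsilyloxy)methyl]-2H-chromene-8-carbaldehyde | O=Cc1ccc(OCOC)c2C=C[C@@](C)(CO[Si](C(C)C)(C(C)C)C(C)C)Oc12
F10 | step 5 | (S)-5-hydroxy-2-methyl-2-[(triisopropylsilyloxy)methyl]-2H-chromene-8-carbaldehyde | O=Cc1ccc(O)c2C=C[C@@](C)(CO[Si](C(C)C)(C(C)C)C(C)C)Oc12
F11 | step 1 | (S)-3-(4-methoxybenzyloxy)-2-methylpropane-1,2-diol | OC[C@@](O)(C)COCc1ccc(OC)cc1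
F12 | step 1 | (R)-2-hydroxy-3-(4-methoxybenzyloxy)-2-methylpropanal | O=C[C@@](O)(C)COCc1ccc(OC)cc1
F13 | step 1 | (S)-1-(4-methoxybenzyloxy)-2-methylbut-3-yn-2-ol | C#C[C@@](O)(C)COCc1ccc(OC)cc1
A1 | alternative 1 | (S)-2-(tert-butyldimethylsilyloxymethyl)-8-chloro-5-(methoxymethoxy)-2-methyl-2H-chromene | C[C@@]1(CO[Si](C)(C)C(C)(C)C)C=Cc2c(OCOC)ccc(Cl)c2O1
A2 | alternative 1 | (S,Z)-4-[2-bromo-3-chloro-6-(methoxymethoxy)phenyl]-1-(tert-butyldimethylsilyloxy)-2-methylbut-3-en-2-ol | C[C@@](O)(CO[Si](C)(C)C(C)(C)C)/C=C\c1c(OCOC)ccc(Cl)c1Br
A3 | alternative 2 | 3-[(2R,3S)-3-hydroxy-2-(hydroxymethyl)-5-(methoxymethoxy)-2-methylchroman-8-yl]-5,7-bis(methoxymethoxy)-4H-chromen-4-one | C[C@@]1(CO)[C@@H](O)Cc2c(OCOC)ccc(-c3coc4cc(OCOC)cc(OCOC)c4c3=O)c2O1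
A4 | alternative 2 | 3-(2-hydroxy-3-{[(2S,3S)-3-(hydroxymethyl)-3-methyloxiran-2-yl]methyl}-4-(methoxymethoxy)phenyl)-5,7-bis(methoxymethoxy)-4H-chromen-4-one | C[C@@]1(CO)O[C@H]1Cc1c(OCOC)ccc(-c2coc3cc(OCOC)cc(OCOC)c3c2=O)c1O
A5 | alternative 3 | 2'-hydroxy-3'-[(E)-4-(4-methoxybenzyloxy)-3-methylbut-2-enyl]-4'-(triisopropylsilyloxy)-5,7-bis(methoxymethoxy)isoflavone | Oc1c(C/C=C(\C)COCc2ccc(OC)cc2)c(O[Si](C(C)C)(C(C)C)C(C)C)ccc1-c1coc2cc(OCOC)cc(OCOC)c2c1=O
A6 | alternative 3 | (E)-3-(4-diazo-3-oxobut-1-en-1-yl)-5,7-bis(methoxymethoxy)-4H-chromen-4-one | [N-]=[N+]=CC(=O)/C=C/c1coc2cc(OCOC)cc(OCOC)c2c1=O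
A7 | alternative 3 | (E)-triisopropyl{[6-(4-methoxybenzyloxy)-5-methylhex-4-en-1-yn-1-yl]oxy}silane | CC(C)[Si](C(C)C)(C(C)C)OC#CC/C=C(\C)COCc1ccc(OC)cc1
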